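The readings are calculated with made-up constants.

**Start ratio.** Start from one ratio in the summer run: at 480 h, G over J lost reads 0.220. Don't carry that share to a short run. The proposed steps make L from J and G from L, so G starts with a lag, an induction period.

| flask | J | temperature | remark | time |
|---|---|---|---|---|
| summer | 0.11 M | −30 °C | run made earlier |  |
| autumn | 0.26 M | 20 °C | run made earlier |  |
| amber | 0.17 M | 35 °C |  | 30 h |
| grey | 0.17 M | 5 °C |  | 30 h |
| violet | 0.17 M | 65 °C |  | 30 h |
| green | 0.17 M | −25 °C |  | 30 h |

| run | time / h | G / % | J / % |
|---|---|---|---|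
| summer | 40.0 | 1 | 97 |
| summer | 120 | 2 | 91 |
| summer | 192 | 4 | 82 |
| summer | 288 | 3 | 75 |
| summer | 480 | 9 | 59 |
| autumn | 3.00 | 57 | 0 |
| autumn | 10.0 | 53 | 0 |
| autumn | 15.0 | 51 | 2 |
| autumn | 25.0 | 50 | 0 |
| autumn | 40.0 | 52 | 1 |

(scatter of a reading: 1.5 percentage points)

- in percentages every species weighs as the J in it: one D counts as two
- what may be going on: L <-> X; L <-> G; J -> L; J + L -> D

* which flask leads in amount of G, in percent of the J charged ("all alike" within 1.5 percentage points) (amber / grey / violet / green / all alike)
* how much G is there at the end, in percent of the J charged: amber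
* how much G is there at the end, in percent of the J charged: grey
* how much G is there at the end, in percent of the J charged: violet
* how much G is there at the end, in percent of the J charged: green

**Chain constant.** Let x be the fraction of J lost. While back steps and the side losses of L are small, [L] grows with x, and G gained per unit of x grows with [L]. So [G] follows the square of x, provided both steps speed up alike with temperature; assume that. Divide the last summer G reading by the square of its x to get 0.535, the chain constant, a reading that carries the scatter. Test it at 288 h in the summer run: it gives 3.35%, and the reading is 3%.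

**Green rate.** Here is my own reckoning for green. The summer loss of J gives a first-order constant of 0.00110 h⁻¹. Take the forecast's speed-up of 2.5 to −25 °C, which gives 0.00275 h⁻¹. At this starting rate, x after 30 h is 8.24%. But [J] falls meanwhile, which slows the mean rate by a factor of 0.959. Go round once more: x becomes 7.90%, and the chain constant gives 0.335% G in green.

**The forecast.** The forecast picks grey as leader, with amber 49%, grey 54%, violet 45% and green 1.5%. For green it reckons “About 20% of that appears as G”, and its green figure stands higher than my 0.335%.

**The result.** Grey leads with 62.3%; amber gives 43.6%, violet 27.5% and green 0.316%.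

    L ⇌ X (K = 2.50, k = 2.80 × 10⁻⁵ s⁻¹, Ea = 88.0 kJ mol⁻¹, ΔH = 0 kJ mol⁻¹)
    L ⇌ G (K = 7.40, k = 1.00 × 10⁻⁴ s⁻¹, Ea = 90.0 kJ mol⁻¹, ΔH = −22.0 kJ mol⁻¹)
    J → L (k = 6.50 × 10⁻⁵ s⁻¹, Ea = 88.0 kJ mol⁻¹)
    J + L → D (k = 1.10 × 10⁻⁴ M⁻¹ s⁻¹, Ea = 65.0 kJ mol⁻¹)
    (constants at 5 °C)

In green, L has a half-life of 8.9 d at 14.7 h by the forward step to G alone, longer than the 30 h of the run. At the end of green, L stands at 6.19% and G at 0.316%. Apply the chain constant to the 93.0% of J left in green: it gives 0.262% G. Apply it to the neighbour at −10 °C, with the same charge and time and 42% of J left: it gives 18.2%, and that flask holds 20.3%.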